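**Red's stall.** The red run stopped early. At 4.00 h its left-handed product read 34% of the two substrates charged, which is 38.1 mM from 40.7 mM of reagent, the limiting reagent there, its charge being below the 56 mM of left-handed substrate. The new flask has the same reagent charge and less substrate.

common to all: free catalyst 2.1 mM
- grey: left-handed substrate 25 mM; right-handed substrate 25 mM; reagent 40.7 mM; run made earlier
- red: left-handed substrate 56 mM; right-handed substrate 56 mM; reagent 40.7 mM; run made earlier
- ochre: left-handed substrate 37 mM; right-handed substrate 37 mM; reagent 81 mM; run made earlier
- flask: left-handed substrate 37 mM; right-handed substrate 37 mM; reagent 40.7 mM; time 6.0 h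

- grey (time / h: right-handed substrate / %, left-handed substrate / %, left-handed product / %): 0.833: 46, 9, 39; 2.00: 48, 4, 47; 2.50: 48, 1, 49; 4.00: 48, 0, 48
- red (time / h: right-handed substrate / %, left-handed substrate / %, left-handed product / %): 0.833: 50, 18, 28; 2.00: 49, 13, 33; 2.50: 49, 14, 33; 4.00: 50, 15, 34
- ochre (time / h: right-handed substrate / %, left-handed substrate / %, left-handed product / %): 0.833: 48, 3, 47; 2.00: 49, 0, 48; 2.50: 47, 0, 51; 4.00: 45, 0, 50

(scatter of a reading: 1.5 percentage points)

- free catalyst is single-handed; left-handed substrate and right-handed substrate are mirror images of each other, charged as a racemate, each of them at the stated concentration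

1. whether the excess of right-handed substrate over left-handed substrate among what is left of the two reaches 80% by 6.0 h (yes / no)
2. the highest excess of right-handed substrate over left-handed substrate among what is left of the two up to 6.0 h

**Main step.** I followed one reagent molecule in the flask and first let it take one left-handed substrate, nothing else. An excess of 80% needs [left-handed substrate] at 0.111 of [right-handed substrate], so 4.11 mM, and 32.9 mM must react. I named the reagent call the part of the reagent charge that must react with left-handed substrate to reach the wanted excess: here 80.8%, leaving 7.81 mM spare.

**Adding losses.** Next I took red's 38.1 mM as the usable reagent, and the spare fell to 5.20 mM. Then I added the other fork: the ochre run's right-handed substrate read 49% at 2.00 h and 45% at 4.00 h, about 2.96 mM, though with 81 mM of reagent. Charged in full against the flask, that still left 2.24 mM, since the call plus this loss stays below the usable reagent.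

**Adding pace.** I took the rate as proportional to [left-handed substrate] times [reagent], and the single grey reading at 0.833 h gave a constant near 77.6 L mol⁻¹ h⁻¹, with that reading's scatter on it. With 38.1 mM usable, I reckoned the flask would meet its call at 2.44 h and show an excess of 92.0% at 6.0 h.

**Result.** The forecast said yes with a top of 90%, below my figure, and warned: “A stall would be the main risk.” The flask gave yes and a top of 88.6%, passing 80% at 2.82 h.

    reagent + free catalyst + left-handed substrate → free catalyst + left-handed product (k = 38000 L² mol⁻² h⁻¹)
    reagent + free catalyst + right-handed substrate → free catalyst + right-handed product (k = 460 L² mol⁻² h⁻¹)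
    reagent + free catalyst → spent catalyst A (k = 4.40 L mol⁻¹ h⁻¹)
    2 free catalyst → spent catalyst B (k = 49.0 L mol⁻¹ h⁻¹)

**Call used.** At 6.00 h the flask kept 5.9% of its left-handed substrate. At 3.00 h its excess stood at 80.9% and its reagent at 15.3% of charge, so 84.7% had gone in total, against the call of 80.8%, which counts the part taken by left-handed substrate. For the red run the call comes to 122% of its reagent, and its readings at 4.00 h give an excess of 53.8%.

The earlier runs and the new flask come from a simulation for an exercise, and the scatter is random.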